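**Retrosynthetic overview**

1. The dihydrofuran ring is closed last: the C-3′–C-7 bond forms by Friedel–Crafts capture of a p-quinone-methide-type benzylic cation by ring B inside an 8–O–4′ aryl ether. This mirrors the closure presumed in nature (8–O–4′ coupling of resveratrol to the flavonol 4′-oxygen, then trapping of the quinone methide by C-3′), sets C-3 trans to C-2, and is run together with removal of all seven MOM groups.
2. C-2 is set one step earlier by transfer hydrogenation with dynamic kinetic resolution of the racemising α-aryloxy ketone.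
3. Ring C comes from a chalcone by one-pot Claisen–Schmidt condensation and Algar–Flynn–Oyamada oxidative cyclisation (the chalcone → flavonol logic of flavonoid biosynthesis), then 3-O-methylation.
4. The 8–O–4′ ether comes from O-alkylation of the 4-OH of 2,4,5-trihydroxybenzaldehyde with the α-bromoketone cut from resveratrol. The ring A ketone comes from a ketone-directed C–H hydroxylation, which fixes the 6-methyl pattern.
5. Ring order: ring A (bought) → ring C → dihydrofuran ring.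

Assumption: the target is the trans-(2S,3S) isomer encoded by the SMILES; the three starting materials are catalogue compounds; MOM = methoxymethyl.

**Route**

Step 1
Reactants: 1 (E)-resveratrol
Product: 2 (E)-3,4′,5-tris(methoxymethoxy)stilbene
Conditions: NaH (3.6 equiv), MOMCl (3.5 equiv), DMF, 0 °C → rt
Reagents that add atoms: chloromethyl methyl ether (MOMCl), COCCl
Why: Williamson-type O-alkylation of the three phenoxides gives acetals that survive the later base, peroxide and hydride steps and fall off in the final acid step.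

Step 2
Reactants: 2 (E)-3,4′,5-tris(methoxymethoxy)stilbene
Product: 4 rac-2-bromo-2-[3,5-bis(methoxymethoxy)phenyl]-1-[4-(methoxymethoxy)phenyl]ethanone, via bromohydrin 3 (not isolated)
Conditions: NBS (1.05 equiv), DMSO/H2O, 0 °C; then IBX (1.5 equiv), rt
Reagents that add atoms: N-bromosuccinimide, O=C1CCC(=O)N1Br; water, O
Why: Dalton bromohydrin formation (anti addition, oxygen at the carbon whose cation is stabilised by the p-alkoxyphenyl ring, bromine next to the 3,5-dioxygenated ring) followed by IBX alcohol oxidation puts the carbonyl at C-7 and the leaving group at C-8.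

Step 3
Reactants: 4 rac-2-bromo-2-[3,5-bis(methoxymethoxy)phenyl]-1-[4-(methoxymethoxy)phenyl]ethanone; 5 2,4,5-trihydroxybenzaldehyde
Product: 6 rac-4-{1-[3,5-bis(methoxymethoxy)phenyl]-2-[4-(methoxymethoxy)phenyl]-2-oxoethoxy}-2,5-dihydroxybenzaldehyde
Conditions: KHCO3 (1.2 equiv), DMF, 25 °C, argon
Reagents that add atoms: none
Why: SN2 Williamson etherification in which the weak base ionises only the 4-OH (para to the formyl group, the most acidic; 2-OH is hydrogen-bonded, 5-OH is meta), fixing the 8–O–4′ bond and the later position of the ring oxygen.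

Step 4
Reactants: 6 rac-4-{1-[3,5-bis(methoxymethoxy)phenyl]-2-[4-(methoxymethoxy)phenyl]-2-oxoethoxy}-2,5-dihydroxybenzaldehyde
Product: 7 rac-4-{1-[3,5-bis(methoxymethoxy)phenyl]-2-[4-(methoxymethoxy)phenyl]-2-oxoethoxy}-2,5-bis(methoxymethoxy)benzaldehyde
Conditions: MOMCl (3 equiv), i-Pr2NEt (4 equiv), CH2Cl2, 0 → 40 °C
Reagents that add atoms: chloromethyl methyl ether (MOMCl), COCCl
Why: acetal protection of the two remaining phenols under amine base, which does not enolise the keto ether; alkylation of the open phenol form also drains any cyclic hemiketal between 5-OH and the ketone.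

Step 5
Reactants: 8 1-(2,4-dihydroxy-3-methylphenyl)ethanone
Product: 9 1-[2,4-bis(methoxymethoxy)-3-methylphenyl]ethanone
Conditions: NaH (2.2 equiv), MOMCl (2.4 equiv), DMF, 0 °C → rt
Reagents that add atoms: chloromethyl methyl ether (MOMCl), COCCl
Why: Williamson-type O-alkylation of both phenoxides, including the hydrogen-bonded 2-OH, which needs full deprotonation.

Step 6
Reactants: 9 1-[2,4-bis(methoxymethoxy)-3-methylphenyl]ethanone
Product: 11 1-[6-hydroxy-2,4-bis(methoxymethoxy)-3-methylphenyl]ethanone, via aryl boronate 10 (not isolated)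
Conditions: [Ir(OMe)(cod)]2 (2.5 mol%), AsPh3 (10 mol%), B2pin2 (1.2 equiv), octane, 120 °C; then Oxone (2KHSO5·KHSO4·K2SO4), acetone/H2O, 0 °C, 15 min
Reagents that add atoms: bis(pinacolato)diboron, CC1(C)OB(OC1(C)C)B1OC(C)(C)C(C)(C)O1 (boron carried only in 10); Oxone as KHSO5, [K+].[O-]S(=O)(=O)OO
Why: ketone-directed iridium-catalysed ortho C–H borylation reaches the only free ortho position, and one-pot boronate oxidation gives the single free phenol para to the methyl group, so ring C can later close only to the 6-methyl isomer.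

Step 7
Reactants: 11 1-[6-hydroxy-2,4-bis(methoxymethoxy)-3-methylphenyl]ethanone; 7 rac-4-{1-[3,5-bis(methoxymethoxy)phenyl]-2-[4-(methoxymethoxy)phenyl]-2-oxoethoxy}-2,5-bis(methoxymethoxy)benzaldehyde
Product: 13 rac-2-[4-{1-[3,5-bis(methoxymethoxy)phenyl]-2-[4-(methoxymethoxy)phenyl]-2-oxoethoxy}-2,5-bis(methoxymethoxy)phenyl]-3-hydroxy-5,7-bis(methoxymethoxy)-6-methyl-4H-chromen-4-one, via chalcone 12 (not isolated)
Conditions: KOH (50% aq), EtOH, rt, argon, 48 h; then MeOH, 30% H2O2, 0 °C → rt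
Reagents that add atoms: hydrogen peroxide, OO
Why: Claisen–Schmidt condensation then Algar–Flynn–Oyamada oxidative cyclisation builds ring C at the flavonol level, as chalcones do in flavonoid biosynthesis; the side-chain ketone has no route to dehydration and only equilibrates.

Step 8
Reactants: 13 rac-2-[4-{1-[3,5-bis(methoxymethoxy)phenyl]-2-[4-(methoxymethoxy)phenyl]-2-oxoethoxy}-2,5-bis(methoxymethoxy)phenyl]-3-hydroxy-5,7-bis(methoxymethoxy)-6-methyl-4H-chromen-4-one
Product: 14 rac-2-[4-{1-[3,5-bis(methoxymethoxy)phenyl]-2-[4-(methoxymethoxy)phenyl]-2-oxoethoxy}-2,5-bis(methoxymethoxy)phenyl]-3-methoxy-5,7-bis(methoxymethoxy)-6-methyl-4H-chromen-4-one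
Conditions: MeI (1.2 equiv), K2CO3 (1.5 equiv), acetone, rt
Reagents that add atoms: iodomethane, CI
Why: Williamson O-methylation of the only free and far most acidic hydroxyl (flavonol 3-OH); it is done before the reduction because a free 3-hydroxy-4-keto unit would chelate the ruthenium catalyst.

Step 9
Reactants: 14 rac-2-[4-{1-[3,5-bis(methoxymethoxy)phenyl]-2-[4-(methoxymethoxy)phenyl]-2-oxoethoxy}-2,5-bis(methoxymethoxy)phenyl]-3-methoxy-5,7-bis(methoxymethoxy)-6-methyl-4H-chromen-4-one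
Product: 15 2-[4-{(1R,2R)-1-[3,5-bis(methoxymethoxy)phenyl]-2-hydroxy-2-[4-(methoxymethoxy)phenyl]ethoxy}-2,5-bis(methoxymethoxy)phenyl]-3-methoxy-5,7-bis(methoxymethoxy)-6-methyl-4H-chromen-4-one
Conditions: RuCl[(S,S)-TsDPEN](p-cymene) (3 mol%), HCO2H/Et3N (5:2), DMF, 40 °C
Reagents that add atoms: none
Why: Noyori–Ikariya asymmetric transfer hydrogenation with dynamic kinetic resolution, in which the α-aryl-α-aryloxy centre racemises in the amine medium and, by analogy with rac-benzoin → (R,R)-hydrobenzoin with the same catalyst, is funnelled to 1R (the future C-2); the carbinol centre (2R) is erased in step 10 and the chromone carbonyl is a vinylogous ester that is not reduced.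

Step 10
Reactants: 15 2-[4-{(1R,2R)-1-[3,5-bis(methoxymethoxy)phenyl]-2-hydroxy-2-[4-(methoxymethoxy)phenyl]ethoxy}-2,5-bis(methoxymethoxy)phenyl]-3-methoxy-5,7-bis(methoxymethoxy)-6-methyl-4H-chromen-4-one
Product: 17 2-[(2S,3S)-2-(3,5-dihydroxyphenyl)-4,7-dihydroxy-3-(4-hydroxyphenyl)-2,3-dihydro-1-benzofuran-5-yl]-5,7-dihydroxy-3-methoxy-6-methyl-4H-chromen-4-one, via hepta-MOM dihydrobenzofuran 16 (not isolated)
Conditions: TFA (5 equiv), CH2Cl2 (0.01 M), −20 → 0 °C; then 3 M HCl, MeOH, 45 °C, argon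
Reagents that add atoms: none
Why: intramolecular Friedel–Crafts alkylation (5-exo) of the p-alkoxybenzylic cation, an O-alkylated p-quinone methide, by C-3′ of ring B (ortho to two oxygens) closes the dihydrofuran ring as presumed in nature, with the new aryl-bearing centre trans to the fixed 3,5-dioxygenated aryl group (the (1R) ether carbon becomes 2S by a priority change only, the new centre is 3S); acetal methanolysis then frees the seven phenols.

**Compound list**

1 | (E)-resveratrol, 5-[(E)-2-(4-hydroxyphenyl)ethenyl]benzene-1,3-diol | Oc1ccc(/C=C/c2cc(O)cc(O)c2)cc1 | starting material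
2 | (E)-3,4′,5-tris(methoxymethoxy)stilbene | COCOc1ccc(/C=C/c2cc(OCOC)cc(OCOC)c2)cc1 | intermediate
3 | rac-(1R,2S)-2-bromo-2-[3,5-bis(methoxymethoxy)phenyl]-1-[4-(methoxymethoxy)phenyl]ethanol (anti-addition bromohydrin, one enantiomer drawn) | O[C@H](c1ccc(OCOC)cc1)[C@@H](Br)c1cc(OCOC)cc(OCOC)c1 | intermediate
4 | rac-2-bromo-2-[3,5-bis(methoxymethoxy)phenyl]-1-[4-(methoxymethoxy)phenyl]ethanone | COCOc1ccc(cc1)C(=O)C(Br)c1cc(OCOC)cc(OCOC)c1 | intermediate
5 | 2,4,5-trihydroxybenzaldehyde | O=Cc1cc(O)c(O)cc1O | starting material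
6 | rac-4-{1-[3,5-bis(methoxymethoxy)phenyl]-2-[4-(methoxymethoxy)phenyl]-2-oxoethoxy}-2,5-dihydroxybenzaldehyde | O=Cc1cc(O)c(OC(C(=O)c2ccc(OCOC)cc2)c2cc(OCOC)cc(OCOC)c2)cc1O | intermediate
7 | rac-4-{1-[3,5-bis(methoxymethoxy)phenyl]-2-[4-(methoxymethoxy)phenyl]-2-oxoethoxy}-2,5-bis(methoxymethoxy)benzaldehyde | O=Cc1cc(OCOC)c(OC(C(=O)c2ccc(OCOC)cc2)c2cc(OCOC)cc(OCOC)c2)cc1OCOC | intermediate
8 | 1-(2,4-dihydroxy-3-methylphenyl)ethanone | CC(=O)c1ccc(O)c(C)c1O | starting material
9 | 1-[2,4-bis(methoxymethoxy)-3-methylphenyl]ethanone | CC(=O)c1ccc(OCOC)c(C)c1OCOC | intermediate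
10 | 1-[2,4-bis(methoxymethoxy)-3-methyl-6-(4,4,5,5-tetramethyl-1,3,2-dioxaborolan-2-yl)phenyl]ethanone | CC(=O)c1c(B2OC(C)(C)C(C)(C)O2)cc(OCOC)c(C)c1OCOC | intermediate
11 | 1-[6-hydroxy-2,4-bis(methoxymethoxy)-3-methylphenyl]ethanone | CC(=O)c1c(O)cc(OCOC)c(C)c1OCOC | intermediate
12 | rac-(E)-chalcone: (E)-3-[4-{1-[3,5-bis(methoxymethoxy)phenyl]-2-[4-(methoxymethoxy)phenyl]-2-oxoethoxy}-2,5-bis(methoxymethoxy)phenyl]-1-[6-hydroxy-2,4-bis(methoxymethoxy)-3-methylphenyl]prop-2-en-1-one | O=C(/C=C/c1cc(OCOC)c(OC(C(=O)c2ccc(OCOC)cc2)c2cc(OCOC)cc(OCOC)c2)cc1OCOC)c1c(O)cc(OCOC)c(C)c1OCOC | intermediate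
13 | rac-2-[4-{1-[3,5-bis(methoxymethoxy)phenyl]-2-[4-(methoxymethoxy)phenyl]-2-oxoethoxy}-2,5-bis(methoxymethoxy)phenyl]-3-hydroxy-5,7-bis(methoxymethoxy)-6-methyl-4H-chromen-4-one | COCOc1cc2oc(-c3cc(OCOC)c(OC(C(=O)c4ccc(OCOC)cc4)c4cc(OCOC)cc(OCOC)c4)cc3OCOC)c(O)c(=O)c2c(OCOC)c1C | intermediate
14 | rac-2-[4-{1-[3,5-bis(methoxymethoxy)phenyl]-2-[4-(methoxymethoxy)phenyl]-2-oxoethoxy}-2,5-bis(methoxymethoxy)phenyl]-3-methoxy-5,7-bis(methoxymethoxy)-6-methyl-4H-chromen-4-one | COCOc1cc2oc(-c3cc(OCOC)c(OC(C(=O)c4ccc(OCOC)cc4)c4cc(OCOC)cc(OCOC)c4)cc3OCOC)c(OC)c(=O)c2c(OCOC)c1C | intermediate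
15 | 2-[4-{(1R,2R)-1-[3,5-bis(methoxymethoxy)phenyl]-2-hydroxy-2-[4-(methoxymethoxy)phenyl]ethoxy}-2,5-bis(methoxymethoxy)phenyl]-3-methoxy-5,7-bis(methoxymethoxy)-6-methyl-4H-chromen-4-one | COCOc1cc2oc(-c3cc(OCOC)c(O[C@@H]([C@H](O)c4ccc(OCOC)cc4)c4cc(OCOC)cc(OCOC)c4)cc3OCOC)c(OC)c(=O)c2c(OCOC)c1C | intermediate
16 | 2-[(2S,3S)-2-[3,5-bis(methoxymethoxy)phenyl]-4,7-bis(methoxymethoxy)-3-[4-(methoxymethoxy)phenyl]-2,3-dihydro-1-benzofuran-5-yl]-3-methoxy-5,7-bis(methoxymethoxy)-6-methyl-4H-chromen-4-one | COc1c(-c2cc(OCOC)c3c(c2OCOC)[C@H](c2ccc(OCOC)cc2)[C@@H](c2cc(OCOC)cc(OCOC)c2)O3)oc2cc(OCOC)c(C)c(OCOC)c2c1=O | intermediate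
17 | 2-[(2S,3S)-2-(3,5-dihydroxyphenyl)-4,7-dihydroxy-3-(4-hydroxyphenyl)-2,3-dihydro-1-benzofuran-5-yl]-5,7-dihydroxy-3-methoxy-6-methyl-4H-chromen-4-one (CNP0218412.2) | COc1c(-c2cc(O)c3c(c2O)[C@H](c2ccc(O)cc2)[C@@H](c2cc(O)cc(O)c2)O3)oc2cc(O)c(C)c(O)c2c1=O | target

**Totals and risks**

Total step count: 10. Longest linear sequence: 8 (steps 1, 2, 3, 4, 7, 8, 9, 10 from resveratrol; the ring A branch, steps 5 and 6, joins at step 7).

Steps most likely to fail:

Step 7. The chalcone carries a 6′-OMOM group and an ortho-OMOM group on the aldehyde-derived ring, both of which favour aurone formation under Algar–Flynn–Oyamada conditions, and the keto ether is exposed to KOH and peroxide. The fallback sets out from chalcone 12, isolated after the KOH stage. Heating with I2 (10 mol%) in DMSO at 110 °C closes ring C at the flavone level, without peroxide, to give the 3-unsubstituted flavone F1. Epoxidation of its 2,3-double bond with DMDO (acetone/CH2Cl2, 0 °C) and opening with catalytic TsOH installs the 3-hydroxyl, and the route is rejoined at flavonol 13.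

Step 9. The ketone is hindered, and the pairing of the racemising centre with the catalyst is inferred from benzoin, not proven for an α-aryloxy group. If the pairing turns out opposite, the (R,R)-catalyst is used; that is only a change of conditions. The fallback gives up catalytic control and sets out from ketone 14. NaBH4 (MeOH/THF, 0 °C) gives the carbinol stereoisomer mixture F2. TFA cyclisation as in the first stage of step 10, which is trans-selective whatever the carbinol configuration, gives the racemic trans hepta-MOM dihydrobenzofuran F3. Preparative chiral SFC on amylose tris(3,5-dimethylphenylcarbamate) then delivers 16, here isolated, which is deprotected as in step 10.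

Step 10. The cation can lose H-8 to give an enol ether (hydrolytic loss of the stilbene unit), alkylate another molecule, or close to some cis isomer. The fallback avoids the cation and sets out from ketone 14. The seven acetals are removed first (3 M HCl, MeOH, 40 °C; the ketone cannot ionise) to give the heptahydroxy keto ether F4. Reduction under the step 9 conditions gives the free (1R,2R)-carbinol F5. Its free 4-hydroxybenzyl alcohol is then converted into the neutral p-quinone methide with (PhO)2P(O)OH (10 mol%) in HFIP at rt. Conjugate addition of C-3′ closes the ring; any benzodioxane formed through the 5′-OH is a reversible aryl ether. The route is rejoined at 17.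

**Further compounds**

F1 | step 7 | rac-2-[4-{1-[3,5-bis(methoxymethoxy)phenyl]-2-[4-(methoxymethoxy)phenyl]-2-oxoethoxy}-2,5-bis(methoxymethoxy)phenyl]-5,7-bis(methoxymethoxy)-6-methyl-4H-chromen-4-one | COCOc1cc2oc(-c3cc(OCOC)c(OC(C(=O)c4ccc(OCOC)cc4)c4cc(OCOC)cc(OCOC)c4)cc3OCOC)cc(=O)c2c(OCOC)c1C
F2 | step 9 | 2-[4-{1-[3,5-bis(methoxymethoxy)phenyl]-2-hydroxy-2-[4-(methoxymethoxy)phenyl]ethoxy}-2,5-bis(methoxymethoxy)phenyl]-3-methoxy-5,7-bis(methoxymethoxy)-6-methyl-4H-chromen-4-one, all four stereoisomers | COCOc1cc2oc(-c3cc(OCOC)c(OC(C(O)c4ccc(OCOC)cc4)c4cc(OCOC)cc(OCOC)c4)cc3OCOC)c(OC)c(=O)c2c(OCOC)c1C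
F3 | step 9 | racemic trans hepta-MOM dihydrobenzofuran, 1:1 mixture of 16 and its (2R,3R)-enantiomer | COc1c(-c2cc(OCOC)c3c(c2OCOC)[C@H](c2ccc(OCOC)cc2)[C@@H](c2cc(OCOC)cc(OCOC)c2)O3)oc2cc(OCOC)c(C)c(OCOC)c2c1=O.COc1c(-c2cc(OCOC)c3c(c2OCOC)[C@@H](c2ccc(OCOC)cc2)[C@H](c2cc(OCOC)cc(OCOC)c2)O3)oc2cc(OCOC)c(C)c(OCOC)c2c1=O
F4 | step 10 | rac-2-[4-{1-(3,5-dihydroxyphenyl)-2-(4-hydroxyphenyl)-2-oxoethoxy}-2,5-dihydroxyphenyl]-5,7-dihydroxy-3-methoxy-6-methyl-4H-chromen-4-one | COc1c(-c2cc(O)c(OC(C(=O)c3ccc(O)cc3)c3cc(O)cc(O)c3)cc2O)oc2cc(O)c(C)c(O)c2c1=O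
F5 | step 10 | 2-[4-{(1R,2R)-1-(3,5-dihydroxyphenyl)-2-hydroxy-2-(4-hydroxyphenyl)ethoxy}-2,5-dihydroxyphenyl]-5,7-dihydroxy-3-methoxy-6-methyl-4H-chromen-4-one | COc1c(-c2cc(O)c(O[C@@H]([C@H](O)c3ccc(O)cc3)c3cc(O)cc(O)c3)cc2O)oc2cc(O)c(C)c(O)c2c1=O
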